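**Retrosynthetic overview**

1. Target 27 comes from O-acylation of the enolate of 1,2-diketone 24; 24 comes from coumarin 21 by desilylation, carbinol oxidation and α-methylene oxidation.
2. Ring B (the pyran-2-one) is closed last, from salicylaldehyde 18 and a two-carbon ketenylidene ylide (bonds O1–C2 and C3=C4).
3. Ring A (the benzene ring) is built first. The strategy rests on its four contiguous substituted carbons, C4a (carbon, C4), C8a (oxygen, O1), C8 (side chain) and C7 (OMe), with C5 and C6 bearing only H. A vinylketene and a 1-methoxyalkyne give exactly this pattern (bonds C5–C6, C8a–C8, C6–C7, C8a–C4a).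
4. Diazo enone 6 comes from a Wittig reaction and a detrifluoroacetylative diazo transfer; methoxyalkyne 12 comes from lithium methoxyacetylide and 3-methylbutanal.

Key step: step 5

Remark: the target has no stereocentre. The carbinol carbon made in step 3 is carried as the racemate and becomes a carbonyl in step 9. Coumarin numbering (O1, C2 … C8a) is used for all ring atoms.

**Route**

Step 1
Reactants: 1 2,2-dimethoxyacetaldehyde (commercial 60% aqueous solution); 2 1-(triphenylphosphoranylidene)propan-2-one
Product: 3 (E)-5,5-dimethoxypent-3-en-2-one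
Conditions: CH2Cl2, rt
Reagents that add atoms: none
Why: Wittig olefination with a stabilised acyl ylide, which tolerates the water of the aldehyde solution and should give the E-enone.

Step 2
Reactants: 3 (E)-5,5-dimethoxypent-3-en-2-one
Product: 6 (E)-1-diazo-5,5-dimethoxypent-3-en-2-one, via lithium dienolate 4 (not isolated), via trifluoroacetyl diketone 5 (not isolated)
Conditions: LiN(SiMe3)2, THF, −78 °C; CF3CO2CH2CF3; then 4-AcNHC6H4SO2N3, Et3N, H2O, MeCN, rt
Reagents that add atoms: 4-acetamidobenzenesulfonyl azide, CC(=O)Nc1ccc(cc1)S(=O)(=O)N=[N+]=[N-] (gives the N2 unit of 6); 2,2,2-trifluoroethyl trifluoroacetate, O=C(OCC(F)(F)F)C(F)(F)F (gives the CF3CO group of 5, lost again on the way to 6)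
Why: Detrifluoroacetylative diazo transfer: kinetic deprotonation of the methyl group, Claisen-type trifluoroacetylation to activate that carbon, then Regitz-type diazo transfer with loss of the trifluoroacetyl group as the N-acylsulfonamide, the standard access to α'-diazo enones.

Step 3
Reactants: 7 2-chloro-1,1-dimethoxyethane; 8 3-methylbutanal
Product: 11 1-methoxy-5-methylhex-1-yn-3-ol (racemic), via lithium methoxyacetylide 9 (not isolated), via lithium alkoxide 10 (not isolated)
Conditions: Et2NH, n-BuLi (3.3 equiv each), THF, 0 °C; then 8, −78 → 0 °C; aq NaHCO3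
Reagents that add atoms: none
Why: Lithium diethylamide eliminates MeOH and then HCl from the chloroacetal and deprotonates the methoxyacetylene formed, and the acetylide adds 1,2 to the aldehyde; the carbinol centre forms as the racemate, and the basic work-up keeps the acid-labile ynol ether from Meyer–Schuster rearrangement.

Step 4
Reactants: 11 1-methoxy-5-methylhex-1-yn-3-ol (racemic)
Product: 12 tert-butyl[(1-methoxy-5-methylhex-1-yn-3-yl)oxy]dimethylsilane (racemic)
Conditions: TBSCl, imidazole, DMF, 0 °C → rt
Reagents that add atoms: tert-butyldimethylsilyl chloride, CC(C)(C)[Si](C)(C)Cl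
Why: Imidazole-mediated silylation of a secondary alcohol under non-acidic conditions, which the ynol ether should tolerate.

Step 5
Reactants: 6 (E)-1-diazo-5,5-dimethoxypent-3-en-2-one (1.3 equiv); 12 tert-butyl[(1-methoxy-5-methylhex-1-yn-3-yl)oxy]dimethylsilane (racemic)
Product: 17 2-[1-(tert-butyldimethylsilyloxy)-3-methylbutyl]-6-(dimethoxymethyl)-3-methoxyphenol (racemic), via vinylketene 13 (not isolated), via vinylcyclobutenone 14 (not isolated), via dienylketene 15 (not isolated), via cyclohexadienone 16 (not isolated)
Conditions: hν (254 nm, low-pressure Hg lamp), ClCH2CH2Cl, rt; then 80 °C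
Reagents that add atoms: none
Why: Light expels N2 from 6 and the alkenyl group migrates (photochemical Wolff rearrangement, bond C5–C6) to give vinylketene 13, whose ketene C=C adds ynol ether 12 in a [2+2] cycloaddition (bonds C8a–C8 and C6–C7) to give 4-vinylcyclobutenone 14. Four-electron electrocyclic opening of 14 gives dienylketene 15, which closes ring A by a six-electron disrotatory electrocyclisation between the ketene carbon and the acetal-bearing alkene terminus (bond C8a–C4a), and cyclohexadienone 16 tautomerises to phenol 17. The closest known reaction type is the Danheiser benzannulation in its diazo ketone form with alkoxyalkynes, which gives 2-substituted 3-alkoxyphenols. No stereocentre is created: the carbinol centre of 12 is carried unchanged as the racemate and the sp3 ring carbon of 16 is lost on aromatisation. The step needs the regiochemistry in which the alkyne carbon remote from OMe joins the ketene carbonyl carbon; the polarisation of the ynol ether (nucleophilic β-carbon) against the electrophilic ketene carbon secures it, so that OH, side chain, OMe and the acetal carbon arrive at C8a, C8, C7 and C4a with no aromatic substitution. The methoxy group has no β-hydrogen, so the retro-ene loss of alkene that limits higher alkoxyalkynes at 80 °C cannot occur.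

Step 6
Reactants: 17 2-[1-(tert-butyldimethylsilyloxy)-3-methylbutyl]-6-(dimethoxymethyl)-3-methoxyphenol (racemic)
Product: 18 3-[1-(tert-butyldimethylsilyloxy)-3-methylbutyl]-2-hydroxy-4-methoxybenzaldehyde (racemic)
Conditions: pyridinium p-toluenesulfonate (cat.), acetone/H2O, rt
Reagents that add atoms: water, O
Why: Acid-catalysed hydrolysis of an electron-rich aryl dimethyl acetal, which should be much faster than cleavage of the hindered secondary TBS ether under these mild conditions.

Step 7
Reactants: 18 3-[1-(tert-butyldimethylsilyloxy)-3-methylbutyl]-2-hydroxy-4-methoxybenzaldehyde (racemic); 19 (triphenylphosphoranylidene)ketene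
Product: 21 8-[1-(tert-butyldimethylsilyloxy)-3-methylbutyl]-7-methoxy-2H-chromen-2-one (racemic), via aryl phosphoranylideneacetate 20 (not isolated)
Conditions: toluene, 110 °C
Reagents that add atoms: none
Why: The phenol adds across the cumulated ylide to give ester ylide 20 (bond O1–C2), which closes ring B by intramolecular Wittig reaction on the neighbouring aldehyde (C3=C4, cis by ring constraint), a known coumarin synthesis that avoids the roughly 200 °C needed for the intermolecular variant.

Step 8
Reactants: 21 8-[1-(tert-butyldimethylsilyloxy)-3-methylbutyl]-7-methoxy-2H-chromen-2-one (racemic)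
Product: 22 8-(1-hydroxy-3-methylbutyl)-7-methoxy-2H-chromen-2-one (racemic)
Conditions: TBAF, AcOH, THF, 0 °C → rt
Reagents that add atoms: none
Why: Fluoride-induced desilylation, with acetic acid buffering to protect the lactone from basic opening.

Step 9
Reactants: 22 8-(1-hydroxy-3-methylbutyl)-7-methoxy-2H-chromen-2-one (racemic)
Product: 23 7-methoxy-8-(3-methylbutanoyl)-2H-chromen-2-one
Conditions: Dess–Martin periodinane, CH2Cl2, rt
Reagents that add atoms: none
Why: Dess–Martin oxidation of a hindered secondary benzylic alcohol to the aryl ketone under near-neutral conditions; the only stereocentre of the route is removed here.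

Step 10
Reactants: 23 7-methoxy-8-(3-methylbutanoyl)-2H-chromen-2-one
Product: 24 1-(7-methoxy-2-oxo-2H-chromen-8-yl)-3-methylbutane-1,2-dione
Conditions: SeO2, 1,4-dioxane/H2O, 100 °C
Reagents that add atoms: selenium dioxide, O=[Se]=O
Why: Riley oxidation of the only α-methylene group of an aryl alkyl ketone to the 1,2-diketone through the enol and a selenous ester; the coumarin has no allylic C–H that could compete.

Step 11
Reactants: 24 1-(7-methoxy-2-oxo-2H-chromen-8-yl)-3-methylbutane-1,2-dione; 25 3-methylbutanoyl chloride
Product: 27 Exotimarin H, 1-(7-methoxy-2-oxo-2H-chromen-8-yl)-3-methyl-1-oxobut-2-en-2-yl 3-methylbutanoate, via lithium enolate 26 (not isolated)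
Conditions: LiN(SiMe3)2, THF, −78 °C; then 25, −78 → 0 °C
Reagents that add atoms: none
Why: The isopropyl methine is the only enolisable position of 24, and its fully substituted lithium enolate should be acylated on oxygen by the hard acid chloride because C-acylation would have to build a quaternary carbon (enolate O-acylation to an enol ester).

**Compound list**

1 | 2,2-dimethoxyacetaldehyde | COC(OC)C=O | starting material
2 | 1-(triphenylphosphoranylidene)propan-2-one | CC(=O)C=P(c1ccccc1)(c1ccccc1)c1ccccc1 | starting material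
3 | (E)-5,5-dimethoxypent-3-en-2-one | COC(OC)/C=C/C(C)=O | intermediate
4 | lithium (3E)-5,5-dimethoxypenta-1,3-dien-2-olate | [Li]OC(=C)/C=C/C(OC)OC | intermediate
5 | (E)-1,1,1-trifluoro-7,7-dimethoxyhept-5-ene-2,4-dione | COC(OC)/C=C/C(=O)CC(=O)C(F)(F)F | intermediate
6 | (E)-1-diazo-5,5-dimethoxypent-3-en-2-one | COC(OC)/C=C/C(=O)C=[N+]=[N-] | intermediate
7 | 2-chloro-1,1-dimethoxyethane | COC(CCl)OC | starting material
8 | 3-methylbutanal | CC(C)CC=O | starting material
9 | lithium methoxyacetylide | [Li]C#COC | intermediate
10 | lithium 1-methoxy-5-methylhex-1-yn-3-olate (racemic) | COC#CC(O[Li])CC(C)C | intermediate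
11 | 1-methoxy-5-methylhex-1-yn-3-ol (racemic) | COC#CC(O)CC(C)C | intermediate
12 | tert-butyl[(1-methoxy-5-methylhex-1-yn-3-yl)oxy]dimethylsilane (racemic) | COC#CC(O[Si](C)(C)C(C)(C)C)CC(C)C | intermediate
13 | (3E)-5,5-dimethoxypenta-1,3-dien-1-one | COC(OC)/C=C/C=C=O | intermediate
14 | 2-[1-(tert-butyldimethylsilyloxy)-3-methylbutyl]-4-[(1E)-3,3-dimethoxyprop-1-en-1-yl]-3-methoxycyclobut-2-en-1-one (mixture of diastereomers) | COC1=C(C(O[Si](C)(C)C(C)(C)C)CC(C)C)C(=O)C1/C=C/C(OC)OC | intermediate
15 | (3E,5E)-2-[1-(tert-butyldimethylsilyloxy)-3-methylbutyl]-3,7,7-trimethoxyhepta-1,3,5-trien-1-one (C2 and C5 cis across C3=C4) | COC(OC)/C=C/C=C(/OC)C(=C=O)C(O[Si](C)(C)C(C)(C)C)CC(C)C | intermediate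
16 | 2-[1-(tert-butyldimethylsilyloxy)-3-methylbutyl]-6-(dimethoxymethyl)-3-methoxycyclohexa-2,4-dien-1-one (mixture of diastereomers) | COC(OC)C1C=CC(OC)=C(C(O[Si](C)(C)C(C)(C)C)CC(C)C)C1=O | intermediate
17 | 2-[1-(tert-butyldimethylsilyloxy)-3-methylbutyl]-6-(dimethoxymethyl)-3-methoxyphenol (racemic) | COc1ccc(C(OC)OC)c(O)c1C(O[Si](C)(C)C(C)(C)C)CC(C)C | intermediate
18 | 3-[1-(tert-butyldimethylsilyloxy)-3-methylbutyl]-2-hydroxy-4-methoxybenzaldehyde (racemic) | COc1ccc(C=O)c(O)c1C(O[Si](C)(C)C(C)(C)C)CC(C)C | intermediate
19 | (triphenylphosphoranylidene)ketene | O=C=C=P(c1ccccc1)(c1ccccc1)c1ccccc1 | starting material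
20 | 2-[1-(tert-butyldimethylsilyloxy)-3-methylbutyl]-6-formyl-3-methoxyphenyl (triphenylphosphoranylidene)acetate (racemic) | COc1ccc(C=O)c(OC(=O)C=P(c2ccccc2)(c2ccccc2)c2ccccc2)c1C(O[Si](C)(C)C(C)(C)C)CC(C)C | intermediate
21 | 8-[1-(tert-butyldimethylsilyloxy)-3-methylbutyl]-7-methoxy-2H-chromen-2-one (racemic) | COc1ccc2ccc(=O)oc2c1C(O[Si](C)(C)C(C)(C)C)CC(C)C | intermediate
22 | 8-(1-hydroxy-3-methylbutyl)-7-methoxy-2H-chromen-2-one (racemic) | COc1ccc2ccc(=O)oc2c1C(O)CC(C)C | intermediate
23 | 7-methoxy-8-(3-methylbutanoyl)-2H-chromen-2-one | COc1ccc2ccc(=O)oc2c1C(=O)CC(C)C | intermediate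
24 | 1-(7-methoxy-2-oxo-2H-chromen-8-yl)-3-methylbutane-1,2-dione | COc1ccc2ccc(=O)oc2c1C(=O)C(=O)C(C)C | intermediate
25 | 3-methylbutanoyl chloride | CC(C)CC(Cl)=O | starting material
26 | lithium 1-(7-methoxy-2-oxo-2H-chromen-8-yl)-3-methyl-1-oxobut-2-en-2-olate | COc1ccc2ccc(=O)oc2c1C(=O)C(O[Li])=C(C)C | intermediate
27 | Exotimarin H, 1-(7-methoxy-2-oxo-2H-chromen-8-yl)-3-methyl-1-oxobut-2-en-2-yl 3-methylbutanoate | COc1ccc2ccc(=O)oc2c1C(=O)C(OC(=O)CC(C)C)=C(C)C | target

**Step count**

Total steps: 11. Longest linear sequence: 9 steps (steps 1, 2, 5, 6, 7, 8, 9, 10, 11; the alkyne branch through steps 3 and 4 is of equal length).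

**Steps most likely to fail**

Step 5. Capture of the short-lived vinylketene by the branched ynol ether may lose out to ketene dimerisation or to acylation of the product phenol by further ketene. The ynol ether may also be degraded by the 254 nm light and the later heating before it is consumed.
Fallback: the methoxyalkyne is replaced by a triisopropylsiloxyalkyne, the most thoroughly documented partner of this benzannulation, and the methyl group is put on at the end. The fallback sets out from 8 and 6 and returns at 22.
- Addition of ethynylmagnesium bromide to 8 in THF should give 5-methylhex-1-yn-3-ol F1, and TBSCl/imidazole its silyl ether tert-butyldimethyl[(5-methylhex-1-yn-3-yl)oxy]silane F2.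
- Deprotonation of F2 with n-BuLi and oxidation of the acetylide with lithium tert-butyl peroxide should give lithium 3-(tert-butyldimethylsilyloxy)-5-methylhex-1-yn-1-olate F3, which is silylated on oxygen with triisopropylsilyl triflate to tert-butyldimethyl({5-methyl-1-[(triisopropylsilyl)oxy]hex-1-yn-3-yl}oxy)silane F4.
- Irradiation of 6 with F4 under the conditions of step 5 should give 2-[1-(tert-butyldimethylsilyloxy)-3-methylbutyl]-6-(dimethoxymethyl)-3-(triisopropylsilyloxy)phenol F5.
- Pyridinium p-toluenesulfonate in aqueous acetone should give 3-[1-(tert-butyldimethylsilyloxy)-3-methylbutyl]-2-hydroxy-4-(triisopropylsilyloxy)benzaldehyde F6, and 19 in hot toluene 8-[1-(tert-butyldimethylsilyloxy)-3-methylbutyl]-7-(triisopropylsilyloxy)-2H-chromen-2-one F7.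
- TBAF removes both silyl groups to give 7-hydroxy-8-(1-hydroxy-3-methylbutyl)-2H-chromen-2-one F8, and MeI with K2CO3 in acetone methylates only the phenol, which returns the material to the route at 22.

Step 10. Enolisation of the hindered, twisted aryl ketone may be slow and leave the oxidation incomplete. The diketone formed may be oxidised further at its isopropyl methine (hydroxylation or dehydrogenation), or organoselenium by-products may form.
Fallback: the oxygen is introduced by enolate hydroxylation and a second alcohol oxidation. The fallback sets out from 23 and returns at 24. Deprotonation of 23 with KN(SiMe3)2 in THF at −78 °C and treatment with 2-(benzenesulfonyl)-3-phenyloxaziridine (Davis oxaziridine) should give 8-(2-hydroxy-3-methylbutanoyl)-7-methoxy-2H-chromen-2-one F9, which Dess–Martin periodinane in CH2Cl2 oxidises to 24.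

Step 11. The amide base or the enolate may attack the electrophilic 1,2-dicarbonyl unit or the lactone (self-condensation, ring opening) faster than clean enolate formation and O-acylation occur, and some C-acylation may compete.
Fallback: the enol is first trapped under soft, amine-base conditions and the acyl group is then exchanged for silicon without any strong base. The fallback sets out from 24 and returns at 27. TMSOTf and Et3N in CH2Cl2 at 0 °C should give 7-methoxy-8-[3-methyl-2-(trimethylsilyloxy)but-2-enoyl]-2H-chromen-2-one F10. Treatment of F10 with 25 and anhydrous CsF in MeCN frees the enolate from silicon in the presence of the acid chloride and should give 27 directly.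

**Further compounds**

F1 | step 5 | 5-methylhex-1-yn-3-ol (racemic) | C#CC(O)CC(C)C
F2 | step 5 | tert-butyldimethyl[(5-methylhex-1-yn-3-yl)oxy]silane (racemic) | C#CC(O[Si](C)(C)C(C)(C)C)CC(C)C
F3 | step 5 | lithium 3-(tert-butyldimethylsilyloxy)-5-methylhex-1-yn-1-olate (racemic) | CC(C)CC(O[Si](C)(C)C(C)(C)C)C#CO[Li]
F4 | step 5 | tert-butyldimethyl({5-methyl-1-[(triisopropylsilyl)oxy]hex-1-yn-3-yl}oxy)silane (racemic) | CC(C)CC(O[Si](C)(C)C(C)(C)C)C#CO[Si](C(C)C)(C(C)C)C(C)C
F5 | step 5 | 2-[1-(tert-butyldimethylsilyloxy)-3-methylbutyl]-6-(dimethoxymethyl)-3-(triisopropylsilyloxy)phenol (racemic) | COC(OC)c1ccc(O[Si](C(C)C)(C(C)C)C(C)C)c(C(O[Si](C)(C)C(C)(C)C)CC(C)C)c1O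
F6 | step 5 | 3-[1-(tert-butyldimethylsilyloxy)-3-methylbutyl]-2-hydroxy-4-(triisopropylsilyloxy)benzaldehyde (racemic) | O=Cc1ccc(O[Si](C(C)C)(C(C)C)C(C)C)c(C(O[Si](C)(C)C(C)(C)C)CC(C)C)c1O
F7 | step 5 | 8-[1-(tert-butyldimethylsilyloxy)-3-methylbutyl]-7-(triisopropylsilyloxy)-2H-chromen-2-one (racemic) | CC(C)CC(O[Si](C)(C)C(C)(C)C)c1c(O[Si](C(C)C)(C(C)C)C(C)C)ccc2ccc(=O)oc12
F8 | step 5 | 7-hydroxy-8-(1-hydroxy-3-methylbutyl)-2H-chromen-2-one (racemic) | CC(C)CC(O)c1c(O)ccc2ccc(=O)oc12
F9 | step 10 | 8-(2-hydroxy-3-methylbutanoyl)-7-methoxy-2H-chromen-2-one (racemic) | COc1ccc2ccc(=O)oc2c1C(=O)C(O)C(C)C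
F10 | step 11 | 7-methoxy-8-[3-methyl-2-(trimethylsilyloxy)but-2-enoyl]-2H-chromen-2-one | COc1ccc2ccc(=O)oc2c1C(=O)C(O[Si](C)(C)C)=C(C)C
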